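The runs are simulated with constants of no real substance; the scatter is artificial.

A charge ratio of 1.52 between the noon and summer runs took the mean product plateau from 19.6 % to 14.9 % of the charge, and this pair of ratios carries the new flask.

| flask | substrate | remark | time |
|---|---|---|---|
| noon | 0.025 M | run made earlier |  |
| summer | 0.038 M | run made earlier |  |
| flask | 0.050 M |  | 12 h |

| run | time / h | substrate / % | product / % |
|---|---|---|---|
| noon | 1.00 | 0 | 18.8 |
| noon | 2.00 | 0.3 | 20.1 |
| noon | 3.00 | 0.3 | 19.9 |
| noon | 6.00 | 0 | 19.5 |
| noon | 12.0 | 0 | 19.7 |
| summer | 1.00 | 0.1 | 15.4 |
| summer | 2.00 | 0.3 | 15.4 |
| summer | 3.00 | 0 | 15.5 |
| summer | 6.00 | 0 | 14.1 |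
| summer | 12.0 | 1.0 | 14.1 |

(scatter of a reading: 0.5 percentage points)

- the reaction counts as stopped when no species that holds the substrate changes by six tenths of a point or more over the second half of the time

- at 12 h, what has stopped the reaction, if anything has (it is still moving / forward and back rates have come level / all of the substrate has reacted)
- conversion of substrate at 12 h
- amount of product at 12 h, in percent of the substrate charged
- amount of product if the flask were left three thousand times as long, in percent of the substrate charged

Time is the first setting. By hand, a longer wait adds product while substrate remains, but noon substrate already reads 0 % at 1.00 h and summer substrate 0.1 %. Noon product then moves from 18.8 % to 19.7 %, against a scatter of 0.5 percentage points, while summer product slips to 14.1 %. So this reckoning expects the flask to stop with its substrate used, and to hold the same product after a far longer wait.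

The charge is the second setting. By hand, a loss that gains on product with concentration lowers the plateau as the charge rises, and the noon run leaves 80.4 % of its charge unseen. The runs measure this as the charge exponent, the logarithm of the plateau ratio over the logarithm of the charge ratio, 0.655. A plateau with substrate at 0 % in the noon run points to kinetic control, not to a level of forward and back rates. The flask has twice the noon charge, so the exponent gives 12.4 % product.

The forecast says all of the substrate has reacted, with conversion 100 %, product 12.3 % at 12 h and 12.2 % after the long wait. Its ground is this: “So most of the substrate leaves by an unseen route, and that route gains with concentration.” Its product figure stands lower than the exponent's 12.4 %.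

The flask ends with this outcome: all of the substrate has reacted. Its conversion is 100 %, its product 12.7 % at 12 h and 12.7 % after the long wait.

    substrate ⇌ intermediate (K = 1.30, k = 0.0110 s⁻¹)
    intermediate → product (k = 0.00440 s⁻¹)
    2 substrate → homo dimer (k = 0.880 M⁻¹ s⁻¹)
    intermediate → decomposed reagent (k = 0.00230 s⁻¹)

Beside its product, the flask holds homo dimer at 80.7 %, each counted as two, and decomposed reagent at 6.63 % at 12.0 h, and the exponent lumps these two together as one unseen share. Product already stands at 12.7 % at 1.20 h, and the exponent's figure lies 0.30 points below the flask's, against a scatter of 0.5 points. On the neighbour flask, charged at 0.800 of the noon charge, the same exponent gives 22.7 %. That neighbour flask, with 0.020 M of substrate, stands at 22.2 % product.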